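The tricycle (longipinane numbering: C1 ketone, C2=C3, cyclobutane C4–C5–C11–C10, gem-dimethyl C6, C7–O, C9–O) is disconnected in its seven-membered ring C5–C6–C7–C8–C9–C10–C11 at C5–C11 and C9–C10. A Lewis-acid-triggered cationic (5+2) cycloaddition lets the trisubstituted ring alkene C10=C11 of a cyclohexene add across the termini C5 and C9 of a cross-conjugated dienone C5=C6(Me)–C7(=O)–C8=C9 attached at C4. Because C4 already links C5 to C10, this one operation closes both the cyclobutane and the cycloheptenone. The precursor is a monocyclic 4-silyloxy-2,6-dimethylcyclohex-2-enyl dienone from an enantioselective Diels–Alder reaction.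

Key step: step 9

Remark: tricyclic compounds are numbered as longipinanes (ring bonds C1–C2–C3–C4–C5–C6–C7–C8–C9–C10–C11–C1, C4–C10, C5–C11; methyls on C3, C6, C6, C10). Stereocentres that are erased later (the silyloxy/hydroxy carbon that becomes C1, and C6 in 13) are carried as epimer mixtures and left open in the SMILES.

Step 1
Reactants: 1 (E)-pent-3-en-2-one
Product: 2 (E)-tert-butyl(dimethyl)(penta-1,3-dien-2-yloxy)silane
Conditions: tert-butyldimethylsilyl triflate, Et3N, CH2Cl2, 0 °C
Reagents that add atoms: tert-butyldimethylsilyl triflate (CC(C)(C)[Si](C)(C)OS(=O)(=O)C(F)(F)F)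
Why: Soft enolisation (silyl triflate/amine) removes a proton from the acetyl methyl group, which should give the 2-silyloxy diene with the E alkene untouched (silyl enol ether formation).

Step 2
Reactants: 2 (E)-tert-butyl(dimethyl)(penta-1,3-dien-2-yloxy)silane; 3 (E)-but-2-enal
Product: 4 (1R,2S,6S)-4-[(tert-butyldimethylsilyl)oxy]-2,6-dimethylcyclohex-3-ene-1-carbaldehyde
Conditions: 3,3-diphenyl-1-(o-tolyl)tetrahydro-1H,3H-pyrrolo[1,2-c][1,3,2]oxazaborole (20 mol%), Tf2NH (20 mol%), CH2Cl2, −78 °C
Reagents that add atoms: none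
Why: Enantioselective Diels–Alder reaction in which the 2-silyloxy and 4-methyl groups both direct the diene CH2 terminus to the β-carbon of the enal, the endo transition state puts the ring C2 methyl cis to the formyl group, the E dienophile fixes the C6 methyl trans to it, and the chiral boron Lewis acid (enantiomer chosen to give the 1R,6S adduct) shields one face of the coordinated enal.

Step 3
Reactants: 5 diethyl [2-(methoxy(methyl)amino)-2-oxoethyl]phosphonate
Product: 6 diethyl [1-(methoxy(methyl)amino)-1-oxopropan-2-yl]phosphonate (racemic)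
Conditions: NaH, THF, 0 °C; then MeI, 0 → 25 °C
Reagents that add atoms: iodomethane (CI)
Why: SN2 alkylation of the stabilised phosphonate carbanion; the new stereocentre is racemic and disappears in the olefination.

Step 4
Reactants: 4 (1R,2S,6S)-4-[(tert-butyldimethylsilyl)oxy]-2,6-dimethylcyclohex-3-ene-1-carbaldehyde; 6 diethyl [1-(methoxy(methyl)amino)-1-oxopropan-2-yl]phosphonate
Product: 7 (E)-3-[(1R,2R,6S)-4-[(tert-butyldimethylsilyl)oxy]-2,6-dimethylcyclohex-3-en-1-yl]-N-methoxy-N,2-dimethylprop-2-enamide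
Conditions: NaH, THF, 0 °C (6 deprotonated first); then 4, −20 → 0 °C
Reagents that add atoms: none
Why: Horner–Wadsworth–Emmons olefination, in which the α-methyl phosphonoacetamide should give the E trisubstituted enamide and the pre-formed sodium phosphonate (no excess base) should leave the α-stereocentre of the aldehyde intact.

Step 5
Reactants: 7 (E)-3-[(1R,2R,6S)-4-[(tert-butyldimethylsilyl)oxy]-2,6-dimethylcyclohex-3-en-1-yl]-N-methoxy-N,2-dimethylprop-2-enamide
Product: 8 (E)-3-[(1S,6S)-2,6-dimethyl-4-oxocyclohex-2-en-1-yl]-N-methoxy-N,2-dimethylprop-2-enamide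
Conditions: Pd(OAc)2 (1.1 equiv), MeCN, 40 °C
Reagents that add atoms: none
Why: Saegusa–Ito oxidation, in which the palladium enolate formed from the silyl enol ether undergoes β-hydride elimination toward the methyl-bearing carbon, placing the C=C bond between the future C10 and C11 and erasing the ring C2 stereocentre.

Step 6
Reactants: 8 (E)-3-[(1S,6S)-2,6-dimethyl-4-oxocyclohex-2-en-1-yl]-N-methoxy-N,2-dimethylprop-2-enamide
Product: 9 (E)-3-[(1S,6S)-4-hydroxy-2,6-dimethylcyclohex-2-en-1-yl]-N-methoxy-N,2-dimethylprop-2-enamide (C4 epimers)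
Conditions: NaBH4, CeCl3·7H2O, MeOH, −78 → −40 °C
Reagents that add atoms: none
Why: Luche reduction adds hydride 1,2 to the enone only (the Weinreb amide is inert), and the new carbinol centre needs no control because it is re-oxidised in step 15.

Step 7
Reactants: 9 (E)-3-[(1S,6S)-4-hydroxy-2,6-dimethylcyclohex-2-en-1-yl]-N-methoxy-N,2-dimethylprop-2-enamide (C4 epimers)
Product: 10 (E)-3-[(1S,6S)-4-[(tert-butyldimethylsilyl)oxy]-2,6-dimethylcyclohex-2-en-1-yl]-N-methoxy-N,2-dimethylprop-2-enamide (C4 epimers)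
Conditions: tert-butyldimethylsilyl chloride, imidazole, DMF, 25 °C
Reagents that add atoms: tert-butyldimethylsilyl chloride (CC(C)(C)[Si](C)(C)Cl)
Why: Silylation of the secondary allylic alcohol masks the oxygen and keeps the ring alkene electron-rich for the key step.

Step 8
Reactants: 10 (E)-3-[(1S,6S)-4-[(tert-butyldimethylsilyl)oxy]-2,6-dimethylcyclohex-2-en-1-yl]-N-methoxy-N,2-dimethylprop-2-enamide (C4 epimers)
Product: 11 (E)-1-[(1S,6S)-4-[(tert-butyldimethylsilyl)oxy]-2,6-dimethylcyclohex-2-en-1-yl]-2-methylpenta-1,4-dien-3-one (C4 epimers)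
Conditions: CH2=CHMgBr, THF, −78 → 0 °C; cold aq. NH4Cl
Reagents that add atoms: vinylmagnesium bromide (C=C[Mg]Br)
Why: Weinreb ketone synthesis, in which the Grignard reagent adds once to give a chelated tetrahedral intermediate that collapses to the cross-conjugated dienone only on quench.

Step 9
Reactants: 11 (E)-1-[(1S,6S)-4-[(tert-butyldimethylsilyl)oxy]-2,6-dimethylcyclohex-2-en-1-yl]-2-methylpenta-1,4-dien-3-one (C4 epimers)
Product: 13 1-[(tert-butyldimethylsilyl)oxy]-13-norlongipin-8-en-7-one (C1/C6 epimers), via aluminium dienolate 12 (not isolated)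
Conditions: Me2AlCl (2 equiv), CH2Cl2, −78 → −20 °C; then aq. KNaC4H4O6
Reagents that add atoms: none
Why: Proposed new method: complexation of the dienone carbonyl by Me2AlCl gives a 3-aluminoxy pentadienyl cation whose terminus C5 is attacked by C11 of the ring alkene (the homoallyl-to-cyclobutyl π-route known from solvolysis of 3-methylbut-3-enyl sulfonates); the tertiary cyclobutyl cation at C10 is then captured by the dienolate terminus C9, and loss of a C9 proton gives dienolate 12 and, on work-up, the enone. The closest known reaction type is the cationic (5+2) cycloaddition of oxidopentadienyl cations with alkenes (perezone-to-pipitzol type), here applied to an acyclic divinyl ketone. The cyclobutane C4–C5–C11–C10 closes by a four-membered π-cyclisation in which both alkene carbons become ring members, and the cycloheptenone closes by seven-membered endo attack of C9 on C10. C11 is set cis to the C4–C5 bond because the one-carbon link C4 can deliver C5 only to the alkene face on which it sits; C5 is set with the chain exo (away from the C1–C2–C3 bridge) by the E geometry and the bulk of the chain; C10 receives C9 on that same exo face because the tether allows nothing else. The step needs alkene capture to outrun the 4π (Nazarov) electrocyclisation of the dienone and proton loss from the cyclobutyl cation, which the unsubstituted vinyl terminus, the low temperature and the electron-rich alkene held one atom away should favour. C6 forms unselectively and is erased in step 10.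

Step 10
Reactants: 13 1-[(tert-butyldimethylsilyl)oxy]-13-norlongipin-8-en-7-one (C1/C6 epimers)
Product: 14 1-[(tert-butyldimethylsilyl)oxy]longipin-8-en-7-one (C1 epimers)
Conditions: LiN(iPr)2, THF, −78 °C; then MeI, DMPU, −78 → 0 °C
Reagents that add atoms: iodomethane (CI)
Why: Alkylation of the cross-conjugated lithium enolate formed by α′-deprotonation at C6 (the only acidic site, since C8 is vinylic and C10 quaternary) creates the gem-dimethyl carbon and removes the C6 stereocentre.

Step 11
Reactants: 14 1-[(tert-butyldimethylsilyl)oxy]longipin-8-en-7-one (C1 epimers)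
Product: 16 9-hydroxy-1-[(tert-butyldimethylsilyl)oxy]longipinan-7-one (C9–OH on the C11 side), via boronate 15 (not isolated)
Conditions: CuCl (5 mol%), NaOtBu (10 mol%), (R)-1-[(SP)-2-(diphenylphosphino)ferrocenyl]ethyldicyclohexylphosphine (6 mol%), B2pin2, MeOH, THF, 25 °C; then NaBO3·4H2O, THF/H2O, 25 °C
Reagents that add atoms: bis(pinacolato)diboron (CC1(C)OB(OC1(C)C)B1OC(C)(C)C(C)(C)O1); sodium perborate, written without water of crystallisation ([Na+].[Na+].O[B-]1(O)OO[B-](O)(O)OO1)
Why: Copper-catalysed conjugate borylation followed by C–B oxidation with retention, in which the chiral bisphosphine–copper boryl complex (ligand enantiomer chosen for the shown C9 configuration) selects the face of C9, because the substrate differentiates the two faces only through remote groups.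

Step 12
Reactants: 16 9-hydroxy-1-[(tert-butyldimethylsilyl)oxy]longipinan-7-one
Product: 17 9-acetoxy-1-[(tert-butyldimethylsilyl)oxy]longipinan-7-ol (7,9-trans)
Conditions: SmI2 (30 mol%), CH3CHO (8 equiv), THF, −10 °C
Reagents that add atoms: acetaldehyde (CC=O)
Why: Evans–Tishchenko reduction, in which the samarium-bound hemiacetal of the C9 hydroxyl and acetaldehyde delivers hydride intramolecularly to the C7 carbonyl on the face of the C9 oxygen, giving the 7,9-trans (1,3-anti) diol with the acetate already on C9 and the C7 hydroxyl free.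

Step 13
Reactants: 17 9-acetoxy-1-[(tert-butyldimethylsilyl)oxy]longipinan-7-ol (7,9-trans)
Product: 18 9-acetoxy-1-[(tert-butyldimethylsilyl)oxy]longipinan-7-yl (Z)-2-methylbut-2-enoate
Conditions: angelic acid, 2,4,6-trichlorobenzoyl chloride, Et3N, toluene, 25 °C; then 17, toluene, 80 °C
Reagents that add atoms: angelic acid, (Z)-2-methylbut-2-enoic acid (C/C=C(/C)C(=O)O)
Why: Yamaguchi-type esterification with the pre-formed mixed anhydride and no nucleophilic catalyst, chosen to acylate the hindered neopentyl-type C7 alcohol without Z-to-E isomerisation of the acyl group.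

Step 14
Reactants: 18 9-acetoxy-1-[(tert-butyldimethylsilyl)oxy]longipinan-7-yl (Z)-2-methylbut-2-enoate
Product: 19 9-acetoxy-1-hydroxylongipinan-7-yl (Z)-2-methylbut-2-enoate (C1 epimers)
Conditions: HF·pyridine, pyridine, THF, 0 → 25 °C
Reagents that add atoms: none
Why: Fluoride-driven cleavage of the silyl ether under buffered conditions that should leave both esters in place.

Step 15
Reactants: 19 9-acetoxy-1-hydroxylongipinan-7-yl (Z)-2-methylbut-2-enoate (C1 epimers)
Product: 21 CNP0260482.1: 9-acetoxy-1-oxolongipin-2-en-7-yl (Z)-2-methylbut-2-enoate, via ketone 20 (not isolated)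
Conditions: 2-iodoxybenzoic acid (IBX, 4 equiv), 4-methoxypyridine N-oxide (4 equiv), DMSO, 25 → 40 °C
Reagents that add atoms: none
Why: The hypervalent iodine reagent oxidises the alcohol to ketone 20 and then dehydrogenates it in the same flask; enolisation is possible only toward C2 because C11 is a bridgehead, so the C2=C3 enone forms and the auxiliary C3 stereocentre is removed.

Compound list
1 | (E)-pent-3-en-2-one | C/C=C/C(C)=O | starting material
2 | (E)-tert-butyl(dimethyl)(penta-1,3-dien-2-yloxy)silane | C/C=C/C(=C)O[Si](C)(C)C(C)(C)C | intermediate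
3 | (E)-but-2-enal | C/C=C/C=O | starting material
4 | (1R,2S,6S)-4-[(tert-butyldimethylsilyl)oxy]-2,6-dimethylcyclohex-3-ene-1-carbaldehyde | O=C[C@H]1[C@@H](C)C=C(O[Si](C)(C)C(C)(C)C)C[C@@H]1C | intermediate
5 | diethyl [2-(methoxy(methyl)amino)-2-oxoethyl]phosphonate | CCOP(=O)(CC(=O)N(C)OC)OCC | starting material
6 | diethyl [1-(methoxy(methyl)amino)-1-oxopropan-2-yl]phosphonate (racemic) | CCOP(=O)(C(C)C(=O)N(C)OC)OCC | intermediate
7 | (E)-3-[(1R,2R,6S)-4-[(tert-butyldimethylsilyl)oxy]-2,6-dimethylcyclohex-3-en-1-yl]-N-methoxy-N,2-dimethylprop-2-enamide | CON(C)C(=O)/C(C)=C/[C@H]1[C@@H](C)C=C(O[Si](C)(C)C(C)(C)C)C[C@@H]1C | intermediate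
8 | (E)-3-[(1S,6S)-2,6-dimethyl-4-oxocyclohex-2-en-1-yl]-N-methoxy-N,2-dimethylprop-2-enamide | CON(C)C(=O)/C(C)=C/[C@H]1C(C)=CC(=O)C[C@@H]1C | intermediate
9 | (E)-3-[(1S,6S)-4-hydroxy-2,6-dimethylcyclohex-2-en-1-yl]-N-methoxy-N,2-dimethylprop-2-enamide (C4 epimers) | CON(C)C(=O)/C(C)=C/[C@H]1C(C)=CC(O)C[C@@H]1C | intermediate
10 | (E)-3-[(1S,6S)-4-[(tert-butyldimethylsilyl)oxy]-2,6-dimethylcyclohex-2-en-1-yl]-N-methoxy-N,2-dimethylprop-2-enamide (C4 epimers) | CON(C)C(=O)/C(C)=C/[C@H]1C(C)=CC(O[Si](C)(C)C(C)(C)C)C[C@@H]1C | intermediate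
11 | (E)-1-[(1S,6S)-4-[(tert-butyldimethylsilyl)oxy]-2,6-dimethylcyclohex-2-en-1-yl]-2-methylpenta-1,4-dien-3-one (C4 epimers) | C=CC(=O)/C(C)=C/[C@H]1C(C)=CC(O[Si](C)(C)C(C)(C)C)C[C@@H]1C | intermediate
12 | chloro(methyl)aluminium 6,8-dienolate of 13 (O-aluminated 13-norlongipina-6,8-dien-7-ol, 1-silyl ether) | C[Al](Cl)OC1C=C[C@@]2(C)[C@@H]3C(O[Si](C)(C)C(C)(C)C)C[C@H](C)[C@H]2[C@@H]3C=1C | intermediate
13 | 1-[(tert-butyldimethylsilyl)oxy]-13-norlongipin-8-en-7-one (C1/C6 epimers) | O=C1C=C[C@@]2(C)[C@@H]3C(O[Si](C)(C)C(C)(C)C)C[C@H](C)[C@H]2[C@@H]3C1C | intermediate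
14 | 1-[(tert-butyldimethylsilyl)oxy]longipin-8-en-7-one (C1 epimers) | O=C1C=C[C@@]2(C)[C@@H]3C(O[Si](C)(C)C(C)(C)C)C[C@H](C)[C@H]2[C@@H]3C1(C)C | intermediate
15 | 9-(4,4,5,5-tetramethyl-1,3,2-dioxaborolan-2-yl)-1-[(tert-butyldimethylsilyl)oxy]longipinan-7-one | O=C1C[C@@H](B2OC(C)(C)C(C)(C)O2)[C@@]3(C)[C@@H]4C(O[Si](C)(C)C(C)(C)C)C[C@H](C)[C@H]3[C@@H]4C1(C)C | intermediate
16 | 9-hydroxy-1-[(tert-butyldimethylsilyl)oxy]longipinan-7-one | O=C1C[C@@H](O)[C@@]2(C)[C@@H]3C(O[Si](C)(C)C(C)(C)C)C[C@H](C)[C@H]2[C@@H]3C1(C)C | intermediate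
17 | 9-acetoxy-1-[(tert-butyldimethylsilyl)oxy]longipinan-7-ol (7,9-trans) | O[C@@H]1C[C@@H](OC(C)=O)[C@@]2(C)[C@@H]3C(O[Si](C)(C)C(C)(C)C)C[C@H](C)[C@H]2[C@@H]3C1(C)C | intermediate
18 | 9-acetoxy-1-[(tert-butyldimethylsilyl)oxy]longipinan-7-yl (Z)-2-methylbut-2-enoate | C/C=C(/C)C(=O)O[C@@H]1C[C@@H](OC(C)=O)[C@@]2(C)[C@@H]3C(O[Si](C)(C)C(C)(C)C)C[C@H](C)[C@H]2[C@@H]3C1(C)C | intermediate
19 | 9-acetoxy-1-hydroxylongipinan-7-yl (Z)-2-methylbut-2-enoate (C1 epimers) | C/C=C(/C)C(=O)O[C@@H]1C[C@@H](OC(C)=O)[C@@]2(C)[C@@H]3C(O)C[C@H](C)[C@H]2[C@@H]3C1(C)C | intermediate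
20 | 9-acetoxy-1-oxolongipinan-7-yl (Z)-2-methylbut-2-enoate | C/C=C(/C)C(=O)O[C@@H]1C[C@@H](OC(C)=O)[C@@]2(C)[C@@H]3C(=O)C[C@H](C)[C@H]2[C@@H]3C1(C)C | intermediate
21 | CNP0260482.1, 9-acetoxy-1-oxolongipin-2-en-7-yl (Z)-2-methylbut-2-enoate | C/C=C(/C)C(=O)O[C@@H]1C[C@@H](OC(C)=O)[C@@]2(C)[C@@H]3C(=O)C=C(C)[C@H]2[C@@H]3C1(C)C | target

Total step count: 15. Longest linear sequence: 14 steps (steps 1, 2, 4–15; step 3 is a one-step side branch).

Steps most likely to fail

1. Step 9 (proposed new method). The cyclobutyl cation/aluminium dienolate pair may collapse by proton transfer (ene-type termination) before the C9–C10 bond forms, or the dienone may undergo 4π electrocyclisation first. The fallback sets out from 11 and returns at 13. The Lewis-acid step is run only to the ene stage (Me2AlCl-promoted intramolecular ene reaction of the enone with the methylcyclohexene unit), which should give 4-{2-[(tert-butyldimethylsilyl)oxy]-4-methyl-7-methylidenebicyclo[3.1.1]heptan-6-yl}pent-1-en-3-one F1. The seven-membered ring is then closed by a radical instead of a cation: Fe(acac)3 and PhSiH3 in EtOH/ethylene glycol at 60 °C transfer a hydrogen atom to the exocyclic methylene, and the tertiary C10 radical adds 7-endo to the vinyl ketone (hydrogen-atom-transfer Giese cyclisation) to give 1-[(tert-butyldimethylsilyl)oxy]-13-norlongipinan-7-one F2. Dehydrogenation with 2-iodoxybenzoic acid (DMSO, 70 °C), possible only toward C8, returns enone 13.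

2. Step 11. Facial selectivity of the conjugate borylation may be poor, because the two faces of C8=C9 differ only through remote groups and catalyst control may not override this. The fallback sets out from 14 and returns at 16, relaying the configuration from a reagent-controlled carbinol. Oxazaborolidine-catalysed borane (CBS) reduction of 14, where the quaternary C6 and the vinyl group are well differentiated, gives 1-[(tert-butyldimethylsilyl)oxy]longipin-8-en-7-ol F3 with the hydroxyl on the C11 side. Hydroxyl-directed epoxidation (VO(acac)2, tBuOOH) delivers oxygen syn to it and gives 8,9-epoxy-1-[(tert-butyldimethylsilyl)oxy]longipinan-7-ol F4. Oxidation with Dess–Martin periodinane gives 8,9-epoxy-1-[(tert-butyldimethylsilyl)oxy]longipinan-7-one F5. SmI2 (THF/MeOH, −78 °C) cleaves the C8–O bond of the α,β-epoxy ketone and returns β-hydroxy ketone 16 with C9 unchanged.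

3. Step 13. The angeloyl group may isomerise Z to E (to the tiglate) during acylation of the hindered C7 alcohol. The fallback sets out from 17 and returns at 18, building the Z alkene on the ester. Acylation of 17 with 2-[bis(2,2,2-trifluoroethoxy)phosphoryl]propanoic acid (DCC, DMAP, CH2Cl2) gives 9-acetoxy-1-[(tert-butyldimethylsilyl)oxy]longipinan-7-yl 2-[bis(2,2,2-trifluoroethoxy)phosphoryl]propanoate F6. Still–Gennari olefination with acetaldehyde (KN(SiMe3)2, 18-crown-6, THF, −78 °C) then forms the Z trisubstituted enoate 18.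

Further compounds
F1 | step 9 | 4-{2-[(tert-butyldimethylsilyl)oxy]-4-methyl-7-methylidenebicyclo[3.1.1]heptan-6-yl}pent-1-en-3-one (ring configuration as in 13; silyloxy carbon and chain methine as epimers) | C=CC(=O)C(C)[C@H]1[C@@H]2[C@@H](C)CC(O[Si](C)(C)C(C)(C)C)[C@H]1C2=C
F2 | step 9 | 1-[(tert-butyldimethylsilyl)oxy]-13-norlongipinan-7-one (C1/C6 epimers) | O=C1CC[C@@]2(C)[C@@H]3C(O[Si](C)(C)C(C)(C)C)C[C@H](C)[C@H]2[C@@H]3C1C
F3 | step 11 | 1-[(tert-butyldimethylsilyl)oxy]longipin-8-en-7-ol (7-OH on the C11 side) | O[C@H]1C=C[C@@]2(C)[C@@H]3C(O[Si](C)(C)C(C)(C)C)C[C@H](C)[C@H]2[C@@H]3C1(C)C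
F4 | step 11 | 8,9-epoxy-1-[(tert-butyldimethylsilyl)oxy]longipinan-7-ol (epoxide syn to 7-OH) | O[C@H]1[C@H]2O[C@H]2[C@@]3(C)[C@@H]4C(O[Si](C)(C)C(C)(C)C)C[C@H](C)[C@H]3[C@@H]4C1(C)C
F5 | step 11 | 8,9-epoxy-1-[(tert-butyldimethylsilyl)oxy]longipinan-7-one | O=C1[C@H]2O[C@H]2[C@@]3(C)[C@@H]4C(O[Si](C)(C)C(C)(C)C)C[C@H](C)[C@H]3[C@@H]4C1(C)C
F6 | step 13 | 9-acetoxy-1-[(tert-butyldimethylsilyl)oxy]longipinan-7-yl 2-[bis(2,2,2-trifluoroethoxy)phosphoryl]propanoate | CC(C(=O)O[C@@H]1C[C@@H](OC(C)=O)[C@@]2(C)[C@@H]3C(O[Si](C)(C)C(C)(C)C)C[C@H](C)[C@H]2[C@@H]3C1(C)C)P(=O)(OCC(F)(F)F)OCC(F)(F)F
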